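## Structural features

The target is an achiral 2-arylbenzofuran. A benzofuran (benzene ring A fused to furan ring B through C3a–C7a) carries at C2 a 7-hydroxy-2,2-dimethylchroman-5-yl group (aromatic ring C fused to dihydropyran ring D), and a single biaryl bond joins benzofuran C2 to chroman C5. Ring A has hydroxyls on C4 and C6, a free C5–H between them, and on C7 a 2-methylbut-3-en-2-yl group whose quaternary carbon sits between the C6 hydroxyl and the furan oxygen on C7a. There is no stereocentre in the target; the only one that appears on the way (the methine that becomes C7) is racemic and vanishes on aromatisation. Ring A is a phloroglucinol-type arene, sensitive to oxidants and to electrophiles at C5 and C3. Its ortho-(1,1-dimethylallyl)phenol can close to a dihydrofuran in strong acid, and the terminal alkene rules out hydrogenolytic deprotection. The real difficulty is the quaternary carbon on C7, because direct C-alkylation of a trioxygenated arene with a prenyl unit gives the linear isomer or positional mixtures; a second, smaller problem is placing the biaryl bond at C5 of a 7-hydroxychroman. The key step uses the 1,3-relationship of the oxygens on C4 and C6 (latent carbonyl carbons) and the fact that the C3a–C7a bond is a furan C3–C2 bond. Ring A can therefore be opened between C4 and C5 to a furan-3-carboxylate (ester carbon = C4) whose C2 substituent is a 2-oxopropyl chain (C7, C6, C5) that already bears the quaternary group.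

## Logic of the disconnections

**19 to 17.** The C4–C5 bond of ring A is cut. C4 becomes the carbonyl carbon of a furan-3-carboxylate and C5/C6 the methyl and carbonyl carbons of a ketone, with 18 as the diketone tautomer between them. The gain is that ring A, with both hydroxyls free and the C7 substituent in place, comes from an open chain on a furan, so no substitution on an electron-rich arene is needed. The demand is that the methyl enolate, not the methine enolate, acylates on carbon. The chroman hydroxyl of 17 is left free as a spectator so that the target forms directly under base and ring A never meets acid.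

**17 to 16.** Only the acetal O–CH2 bond on the chroman oxygen is cut. The timing is deliberate: the acetal is removed while the molecule contains only a deactivated furan ester, before the diol and the ortho-(1,1-dimethylallyl)phenol exist. The demand is that the acetal lasts through steps 4 to 8.

**16 to 14 (through 15).** The CO–CH3 bond is cut. The acid is what the sigmatropic step delivers, and one operation converts it to the ketone. The demand is methyl transfer to the acyl carbon without attack on the furan ester and without loss of the acidic α-hydrogen.

**14 to 11 (through 12 and 13).** The bond between the α-carbon (future C7) and the quaternary carbon is cut, the retron being a γ,δ-unsaturated acid. The quaternary carbon and its vinyl group then come from the O-allyl ester of 10 with no regiochemical alternative. The demand is clean enolisation of the doubly activated methylene and tolerance of the congestion in the [3,3] shift.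

**11 to 9 and 10, and 9 to 8.** The ester C–O bond is cut, and behind it the two methyl esters of 8 are told apart. The gain is a simple diester as the coupling product. The demand is that hydroxide attacks the aliphatic ester and leaves the conjugated furan ester.

**8 to 3 and 7.** The biaryl bond between furan C5 and chroman C5 is cut. The molecule falls into two pieces of similar size, and 3 has a single free α C–H, so no metalated or halogenated furan is needed and no acid-mediated furan closure has to be run in the presence of the acetal. The demand is C–H arylation with a hindered, electron-rich bromide.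

**3 to 1 and 2.** The O1–C5 and C3–C4 bonds of the furan are cut. Both esters and the acetic side chain come from 1 in one condensation. The demand is only the usual regiochemistry of the haloaldehyde condensation.

**7 to 6, and 6 to 4 and 5.** The acetal O–CH2 bond is cut, and then the C4a–C4 and O1–C2 bonds of ring D. The chroman comes from two commercial compounds in one step. The demand is alkylation of 4 at the carbon next to bromine and not between the hydroxyls.

## Other disconnections considered

Alternative 1: The cut removes the biaryl bond C2–C5' and the C4a'–C4' bond to the prenyl carbon. This leads back to 4,6-bis(methoxymethoxy)-7-(2-methylbut-3-en-2-yl)benzofuran (A2), the aryne precursor 1-bromo-2-iodo-3,5-bis(methoxymethoxy)benzene (A3) and a prenyl electrophile. Forward, 2-magnesiated A2 adds to the aryne released from A3 by iodine–magnesium exchange; the alkoxy group next to the triple bond steers the nucleophile to the remote aryne carbon, and the new arylmagnesium is passed to copper and prenylated to give A1.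
- In favour: two C–C bonds form in one flask, the route is convergent, and the polarisation of the aryne fixes the order aryl/prenyl/oxygen on ring C. On that point it is better than the chosen plan, whose step 2 depends on the site selectivity of a resorcinol alkylation.
- Against: A2 already contains the C7 quaternary group and both ring A oxygens, so the main difficulty is only moved. The arylmagnesium, flanked by the benzofuran and an acetal oxygen, must be allylated without allylic transposition. Afterwards four acetals must be removed and ring D closed by acid next to a free ring A, whose own ortho-(1,1-dimethylallyl)phenol can cyclise the same way.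
- Comparison: the mechanism is an organometallic cascade at low temperature, against an enolate condensation under alkoxide. It is the equal or the better of the chosen plan in convergence at the joining step, but probably longer once A2 is counted, and it exposes the finished ring A to acid, which the chosen plan avoids.

Alternative 2: The cut is the C3a–C3 bond of ring B, traced back to racemic flavanone A5, in which ring A is bonded to the carbonyl carbon. Forward, the enol ether of A5 is iodinated at C3 by a hypervalent aryl-iodine oxidant in an orthoformate medium, and ring A shifts from C4 to C3 with loss of iodoarene, giving the trans dihydrobenzofuran ester A4.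
- In favour: the O1–C2–aryl connectivity comes from chalcone and flavanone chemistry without transition-metal coupling, and the position of the 2-aryl group is fixed by construction. On that point it is the equal of the chosen plan.
- Against: A4 has an extra ester and two stereocentres that must be removed again by hydrolysis, decarboxylation and dehydrogenation. The oxidant is an electrophile that can also attack the trioxygenated ring A and the vinyl group. Migration of the electron-rich C2 aryl group (isoflavone formation) and simple dehydrogenation compete with the wanted shift. A5 needs a 2-hydroxyacetophenone that already carries the 1,1-dimethylallyl group, so the prenylation problem returns.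
- Comparison: it edits a preformed ring A, whereas the chosen plan builds ring A and sets the quaternary carbon on an acyclic ester. Mechanistically it is a cationic 1,2-shift with several competing channels, against a condensation driven by aromatisation. In step count it is longer.

Alternative 3: The cut is at the quaternary carbon, whose bonds to one methyl and to the vinyl group are removed, leading to the 7-acetyl compound A7 with a tert-butyl carbonate on the C6 oxygen. Forward, a methyl Grignard reagent adds to the acetyl group, the alkoxide takes over the carbonate, the C6 phenoxide expels it to give the ortho-quinone methide A8, and a vinyl Grignard reagent adds to the exocyclic carbon to give A6.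
- In favour: the quaternary carbon is made in one operation on an intact 2-arylbenzofuran. Locally this is better in step economy than steps 6 to 8 of the chosen plan, and the reagents are simple.
- Against: A8 has two methyl groups on the exocyclic carbon. It is hindered and can lose a proton from a methyl group (1,5-hydrogen shift or deprotonation by the Grignard reagent) instead of accepting the nucleophile. Two different Grignard reagents must act in strict order. A7 needs acylation at C7 and not C5, and a carbonate on the C6 and not the C4 oxygen. A6 still needs acidic removal of two acetals with ring A complete.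
- Comparison: the outcome depends on competition between addition and tautomerisation of a reactive intermediate, whereas the sigmatropic shift of the chosen plan can give one constitution only. It could be shorter overall if A7 were easy to reach, and this is named as its possible advantage.

Key step: step 10

Remark on the chemistry: the target has no stereocentre; compounds 13 to 18 carry one (the carbon that becomes C7), are racemic, and lose it in step 10.

## Route

Step 1
Reactants: 1 dimethyl 3-oxopentanedioate; 2 chloroacetaldehyde
Product: 3 methyl 2-(2-methoxy-2-oxoethyl)furan-3-carboxylate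
Conditions: ClCH2CHO (50% aq.), pyridine, 50 °C
Reagents that add atoms: none
Why: Feist–Benary furan synthesis: the enol of 1 adds to the aldehyde, the enol oxygen displaces chloride and the hydroxydihydrofuran loses water. The aldehyde carbon becomes C4 and the chloromethyl carbon C5, so C5 stays unsubstituted for step 4.

Step 2
Reactants: 4 5-bromoresorcinol (5-bromobenzene-1,3-diol); 5 2-methylbut-3-en-2-ol
Product: 6 5-bromo-2,2-dimethylchroman-7-ol
Conditions: TsOH·H2O (10 mol%), 1,4-dioxane, 80 °C; 4 (2 equiv), slow addition of 5
Reagents that add atoms: none
Why: Acid-catalysed Friedel–Crafts alkylation by the dimethylallyl cation, then Markovnikov addition of the neighbouring hydroxyl to the new trisubstituted alkene (chroman annulation). Attack at C4 of 4, para to one hydroxyl and ortho to the other, is the kinetically preferred site of 5-substituted resorcinols and puts bromine on C5 of the chroman; the isomer from attack between the hydroxyls and any doubly annulated material are to be removed by chromatography. The excess of 4 and slow addition of 5 should hold back a second annulation.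

Step 3
Reactants: 6 5-bromo-2,2-dimethylchroman-7-ol
Product: 7 5-bromo-7-(methoxymethoxy)-2,2-dimethylchroman
Conditions: MOMCl, i-Pr2NEt, CH2Cl2, 0 °C → rt
Reagents that add atoms: chloromethyl methyl ether (MOMCl), COCCl
Why: O-Alkylation of the phenol (Williamson-type acetal ether formation). The acetal should be inert to the palladium catalysis, hydroxide, amide base and cuprate of steps 4 to 8 and leaves under mild acid in step 9.

Step 4
Reactants: 3 methyl 2-(2-methoxy-2-oxoethyl)furan-3-carboxylate; 7 5-bromo-7-(methoxymethoxy)-2,2-dimethylchroman
Product: 8 methyl 2-(2-methoxy-2-oxoethyl)-5-[7-(methoxymethoxy)-2,2-dimethylchroman-5-yl]furan-3-carboxylate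
Conditions: Pd(OAc)2 (5 mol%), PCy3·HBF4 (10 mol%), KOAc (2 equiv), DMA, 120 °C, Ar; 3 (1.5 equiv)
Reagents that add atoms: none
Why: Palladium-catalysed direct C–H arylation of a furan: zerovalent palladium inserts into the C–Br bond and the furan C–H is cleaved by acetate-assisted concerted metalation–deprotonation. C5 is the only free α-position of 3 and the ester on C3 shields C4, so the biaryl bond can form only between furan C5 and chroman C5. KOAc is too weak a base to deprotonate the methylene group, which should prevent α-arylation.

Step 5
Reactants: 8 methyl 2-(2-methoxy-2-oxoethyl)-5-[7-(methoxymethoxy)-2,2-dimethylchroman-5-yl]furan-3-carboxylate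
Product: 9 2-{3-(methoxycarbonyl)-5-[7-(methoxymethoxy)-2,2-dimethylchroman-5-yl]furan-2-yl}acetic acid
Conditions: LiOH·H2O (1.1 equiv), THF/H2O, 0 °C; then 1 M HCl to pH 3–4, 0 °C
Reagents that add atoms: lithium hydroxide, [Li+].[OH-]
Why: Chemoselective saponification. The side-chain heteroarylacetate is a normal aliphatic ester, while the furan-3-carboxylate is a vinylogous carbonate conjugated with the ring oxygen and much less electrophilic, so one equivalent of hydroxide at 0 °C should cleave the side-chain ester only.

Step 6
Reactants: 9 2-{3-(methoxycarbonyl)-5-[7-(methoxymethoxy)-2,2-dimethylchroman-5-yl]furan-2-yl}acetic acid; 10 3-methylbut-2-en-1-ol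
Product: 11 methyl 5-[7-(methoxymethoxy)-2,2-dimethylchroman-5-yl]-2-{2-[(3-methylbut-2-en-1-yl)oxy]-2-oxoethyl}furan-3-carboxylate
Conditions: EDC·HCl, DMAP (10 mol%), CH2Cl2, 0 °C → rt
Reagents that add atoms: none
Why: Steglich esterification through the O-acylisourea and the acylpyridinium ion. The near-neutral conditions leave the acetal and the furan ester untouched.

Step 7
Reactants: 11 methyl 5-[7-(methoxymethoxy)-2,2-dimethylchroman-5-yl]-2-{2-[(3-methylbut-2-en-1-yl)oxy]-2-oxoethyl}furan-3-carboxylate
Product: 14 racemic 2-{3-(methoxycarbonyl)-5-[7-(methoxymethoxy)-2,2-dimethylchroman-5-yl]furan-2-yl}-3,3-dimethylpent-4-enoic acid, via silyl ketene acetal 12 (not isolated), via trimethylsilyl ester 13 (not isolated)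
Conditions: LiN(SiMe3)2, Me3SiCl, THF, −78 °C → rt → 60 °C; then aq. citric acid
Reagents that add atoms: none
Why: Ireland–Claisen rearrangement: the doubly activated methylene is deprotonated and O-silylated to 12, whose [3,3]-sigmatropic shift through a chair-like transition state bonds the α-carbon to the dimethyl-substituted allyl terminus, so the quaternary carbon and the terminal vinyl group can arise in one constitution only. Hydrolysis of the silyl ester 13 on work-up gives 14. The one new stereocentre is not controlled (racemate) and is erased in step 10, so the geometry of 12 does not matter.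

Step 8
Reactants: 14 racemic 2-{3-(methoxycarbonyl)-5-[7-(methoxymethoxy)-2,2-dimethylchroman-5-yl]furan-2-yl}-3,3-dimethylpent-4-enoic acid
Product: 16 racemic methyl 2-(4,4-dimethyl-2-oxohex-5-en-3-yl)-5-[7-(methoxymethoxy)-2,2-dimethylchroman-5-yl]furan-3-carboxylate, via acid chloride 15 (not isolated)
Conditions: Me2C=C(Cl)NMe2, CH2Cl2, 0 °C → rt; then Me2CuLi (from CuI and 2 MeLi), Et2O, −78 °C; aq. NH4Cl
Reagents that add atoms: lithium dimethylcuprate (Me2CuLi), [Li+].C[Cu-]C
Why: The α-chloroenamine turns the acid into 15 without releasing HCl, which spares the acetal, and acylation of the lithium dialkylcuprate then gives the methyl ketone (cuprate ketone synthesis). Me2CuLi attacks an acid chloride at −78 °C but neither the furan ester nor the amide by-product, and it is too weak a base to convert 15 into a ketene.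

Step 9
Reactants: 16 racemic methyl 2-(4,4-dimethyl-2-oxohex-5-en-3-yl)-5-[7-(methoxymethoxy)-2,2-dimethylchroman-5-yl]furan-3-carboxylate
Product: 17 racemic methyl 2-(4,4-dimethyl-2-oxohex-5-en-3-yl)-5-(7-hydroxy-2,2-dimethylchroman-5-yl)furan-3-carboxylate
Conditions: HCl (3 M aq.)/MeOH, 40 °C; aq. NaHCO3 work-up
Reagents that add atoms: none
Why: Acid-catalysed acetal exchange with methanol removes the methoxymethyl group as dimethoxymethane. Done at this stage, on a deactivated furan ester, it keeps acid and the methoxymethyl cation away from the later ring A diol and its ortho-(1,1-dimethylallyl)phenol; the aqueous work-up returns any ketal to the ketone.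

Step 10
Reactants: 17 racemic methyl 2-(4,4-dimethyl-2-oxohex-5-en-3-yl)-5-(7-hydroxy-2,2-dimethylchroman-5-yl)furan-3-carboxylate
Product: 19 2-(7-hydroxy-2,2-dimethylchroman-5-yl)-7-(2-methylbut-3-en-2-yl)benzofuran-4,6-diol (CNP0300714.0), via cyclic 1,3-diketone 18 (not isolated)
Conditions: NaOMe (6 equiv), MeOH (degassed), reflux, Ar; then AcOH, 0 °C
Reagents that add atoms: none
Why: Intramolecular Claisen (Dieckmann-type) condensation followed by aromatisation: methoxide equilibrates the ketone enolates of 17 (the chroman phenol is a spectator phenoxide), the enolate of the acetyl methyl group (future C5) adds to the furan ester carbonyl (future C4), and loss of methoxide gives 18, which enolises at once to the 4,6-diol. The closest known reaction type is the base-mediated cyclisation of 2-(2-oxopropyl)benzoates to naphthalene-1,3-diols, here run on a furan-3-carboxylate. Ring A closes in a six-membered exo-trig mode at the ester carbonyl, with the enolate double bond outside the new ring. No stereocentre is formed; the racemic methine becomes the aromatic carbon C7. The step needs C-acylation through the methyl enolate, although the methine between furan and ketone is the more acidic site. The methine enolate can only O-acylate to an enol lactone, which methoxide reopens, whereas the C-acylation product leaves the equilibrium as the aromatic bis-phenoxide, so the reversible conditions should funnel material through the methyl enolate. The congestion around the methine (quaternary carbon on one side, ester-bearing furan on the other) further lowers the share of its enolate, and because the ketone is largely held as enolate, cleavage of the acetyl group by methoxide should stay minor. The target is released by mild acidification under argon and never meets strong acid.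

## Compound list

1 | dimethyl 3-oxopentanedioate | COC(=O)CC(=O)CC(=O)OC | starting material
2 | chloroacetaldehyde | ClCC=O | starting material
3 | methyl 2-(2-methoxy-2-oxoethyl)furan-3-carboxylate | COC(=O)Cc1occc1C(=O)OC | intermediate
4 | 5-bromoresorcinol (5-bromobenzene-1,3-diol) | Oc1cc(O)cc(Br)c1 | starting material
5 | 2-methylbut-3-en-2-ol | C=CC(C)(C)O | starting material
6 | 5-bromo-2,2-dimethylchroman-7-ol | CC1(C)CCc2c(Br)cc(O)cc2O1 | intermediate
7 | 5-bromo-7-(methoxymethoxy)-2,2-dimethylchroman | COCOc1cc(Br)c2CCC(C)(C)Oc2c1 | intermediate
8 | methyl 2-(2-methoxy-2-oxoethyl)-5-[7-(methoxymethoxy)-2,2-dimethylchroman-5-yl]furan-3-carboxylate | COC(=O)Cc1oc(-c2cc(OCOC)cc3c2CCC(C)(C)O3)cc1C(=O)OC | intermediate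
9 | 2-{3-(methoxycarbonyl)-5-[7-(methoxymethoxy)-2,2-dimethylchroman-5-yl]furan-2-yl}acetic acid | OC(=O)Cc1oc(-c2cc(OCOC)cc3c2CCC(C)(C)O3)cc1C(=O)OC | intermediate
10 | 3-methylbut-2-en-1-ol | CC(C)=CCO | starting material
11 | methyl 5-[7-(methoxymethoxy)-2,2-dimethylchroman-5-yl]-2-{2-[(3-methylbut-2-en-1-yl)oxy]-2-oxoethyl}furan-3-carboxylate | CC(C)=CCOC(=O)Cc1oc(-c2cc(OCOC)cc3c2CCC(C)(C)O3)cc1C(=O)OC | intermediate
12 | methyl 5-[7-(methoxymethoxy)-2,2-dimethylchroman-5-yl]-2-{2-[(3-methylbut-2-en-1-yl)oxy]-2-[(trimethylsilyl)oxy]ethenyl}furan-3-carboxylate (silyl ketene acetal, double-bond geometry not defined) | CC(C)=CCOC(O[Si](C)(C)C)=Cc1oc(-c2cc(OCOC)cc3c2CCC(C)(C)O3)cc1C(=O)OC | intermediate (not isolated)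
13 | racemic trimethylsilyl 2-{3-(methoxycarbonyl)-5-[7-(methoxymethoxy)-2,2-dimethylchroman-5-yl]furan-2-yl}-3,3-dimethylpent-4-enoate | C=CC(C)(C)C(C(=O)O[Si](C)(C)C)c1oc(-c2cc(OCOC)cc3c2CCC(C)(C)O3)cc1C(=O)OC | intermediate (not isolated)
14 | racemic 2-{3-(methoxycarbonyl)-5-[7-(methoxymethoxy)-2,2-dimethylchroman-5-yl]furan-2-yl}-3,3-dimethylpent-4-enoic acid | C=CC(C)(C)C(C(=O)O)c1oc(-c2cc(OCOC)cc3c2CCC(C)(C)O3)cc1C(=O)OC | intermediate
15 | racemic methyl 2-(1-chloro-3,3-dimethyl-1-oxopent-4-en-2-yl)-5-[7-(methoxymethoxy)-2,2-dimethylchroman-5-yl]furan-3-carboxylate (acid chloride) | C=CC(C)(C)C(C(=O)Cl)c1oc(-c2cc(OCOC)cc3c2CCC(C)(C)O3)cc1C(=O)OC | intermediate (not isolated)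
16 | racemic methyl 2-(4,4-dimethyl-2-oxohex-5-en-3-yl)-5-[7-(methoxymethoxy)-2,2-dimethylchroman-5-yl]furan-3-carboxylate | C=CC(C)(C)C(C(C)=O)c1oc(-c2cc(OCOC)cc3c2CCC(C)(C)O3)cc1C(=O)OC | intermediate
17 | racemic methyl 2-(4,4-dimethyl-2-oxohex-5-en-3-yl)-5-(7-hydroxy-2,2-dimethylchroman-5-yl)furan-3-carboxylate | C=CC(C)(C)C(C(C)=O)c1oc(-c2cc(O)cc3c2CCC(C)(C)O3)cc1C(=O)OC | intermediate
18 | racemic 2-(7-hydroxy-2,2-dimethylchroman-5-yl)-7-(2-methylbut-3-en-2-yl)-5,7-dihydrobenzofuran-4,6-dione | C=CC(C)(C)C1C(=O)CC(=O)c2cc(-c3cc(O)cc4c3CCC(C)(C)O4)oc21 | intermediate (not isolated)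
19 | 2-(7-hydroxy-2,2-dimethylchroman-5-yl)-7-(2-methylbut-3-en-2-yl)benzofuran-4,6-diol (CNP0300714.0) | C=CC(C)(C)c1c(O)cc(O)c2cc(-c3cc(O)cc4c3CCC(C)(C)O4)oc12 | target

## Step count and least certain steps

Total: 10 steps. Longest linear sequence: 9 steps (4 to 19 through steps 2 to 10); the furan branch (step 1) joins at step 4.

**Step 10 (key step).** The enolate equilibrium may be drained through the more stabilised methine enolate into O-acylation (enol lactone). The closure itself may be slow because the furan ester is a weak electrophile next to a crowded ketone, and prolonged heating would give methoxide time to cleave the acetyl group. The fallback sets out from 14 and returns at 19, and it moves the nucleophilic carbon into a malonate-type position where no competing enolate matters.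
- Activation of 14 with 1,1'-carbonyldiimidazole and C-acylation of MeO2CCH2CO2K/MgCl2 would give racemic methyl 4-{3-(methoxycarbonyl)-5-[7-(methoxymethoxy)-2,2-dimethylchroman-5-yl]furan-2-yl}-5,5-dimethyl-3-oxohept-6-enoate F1.
- Acidic methanol as in step 9 would give racemic methyl 4-[5-(7-hydroxy-2,2-dimethylchroman-5-yl)-3-(methoxycarbonyl)furan-2-yl]-5,5-dimethyl-3-oxohept-6-enoate F2.
- NaOMe in MeOH would close ring A by Dieckmann condensation of the β-keto ester methylene onto the furan ester, giving methyl 4,6-dihydroxy-2-(7-hydroxy-2,2-dimethylchroman-5-yl)-7-(2-methylbut-3-en-2-yl)benzofuran-5-carboxylate F3.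
- Saponification with aqueous KOH at 90 °C and acidification would decarboxylate the 2,6-dihydroxybenzoic acid to 19.

**Step 2.** Poor site selectivity of the alkylation (attack between the two hydroxyls gives the isomeric chroman) and over-annulation at the second hydroxyl are the likely failures, because a tertiary allyl cation is an unselective electrophile. The fallback sets out from 4 and returns at 6, and it uses acylation, whose preference for the position para to a hydroxyl is firmer. Friedel–Crafts acylation and oxa-Michael closure of 4 with 3-methylbut-2-enoic acid in P2O5/MeSO3H would give 5-bromo-7-hydroxy-2,2-dimethylchroman-4-one F4, and ionic hydrogenation with Et3SiH in CF3CO2H would remove the benzylic carbonyl to give 6.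

**Step 4.** Slow oxidative addition to the hindered, electron-rich bromide, with catalyst decay at 120 °C, and side reaction at the acidic methylene of 3 are the likely failures. The fallback sets out from 3 and 7 and returns at 8, replacing C–H activation by a cross-coupling of two prefunctionalised partners.
- Bromination of 3 with NBS in DMF would give methyl 5-bromo-2-(2-methoxy-2-oxoethyl)furan-3-carboxylate F5.
- Miyaura borylation of 7 (B2pin2, Pd(dppf)Cl2, KOAc, 1,4-dioxane, 90 °C) would give 2-[7-(methoxymethoxy)-2,2-dimethylchroman-5-yl]-4,4,5,5-tetramethyl-1,3,2-dioxaborolane F6.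
- Suzuki–Miyaura coupling of the two (Pd(PPh3)4, K3PO4, 1,4-dioxane/H2O, 80 °C) would give 8.

**Step 8.** Loss of the acidic α-hydrogen of 15 (ketene formation and dimerisation) and incomplete methyl transfer to the neopentyl-like acyl carbon are the likely failures. The fallback sets out from 14 and returns at 16, using a non-basic palladium-catalysed acyl coupling. Thioesterification of 14 (EtSH, EDC·HCl, DMAP, CH2Cl2) would give racemic S-ethyl 2-{3-(methoxycarbonyl)-5-[7-(methoxymethoxy)-2,2-dimethylchroman-5-yl]furan-2-yl}-3,3-dimethylpent-4-enethioate F7, and Fukuyama coupling with MeZnI and PdCl2(PPh3)2 in toluene would give 16.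

## Further compounds

F1 | step 10 | racemic methyl 4-{3-(methoxycarbonyl)-5-[7-(methoxymethoxy)-2,2-dimethylchroman-5-yl]furan-2-yl}-5,5-dimethyl-3-oxohept-6-enoate | C=CC(C)(C)C(C(=O)CC(=O)OC)c1oc(-c2cc(OCOC)cc3c2CCC(C)(C)O3)cc1C(=O)OC
F2 | step 10 | racemic methyl 4-[5-(7-hydroxy-2,2-dimethylchroman-5-yl)-3-(methoxycarbonyl)furan-2-yl]-5,5-dimethyl-3-oxohept-6-enoate | C=CC(C)(C)C(C(=O)CC(=O)OC)c1oc(-c2cc(O)cc3c2CCC(C)(C)O3)cc1C(=O)OC
F3 | step 10 | methyl 4,6-dihydroxy-2-(7-hydroxy-2,2-dimethylchroman-5-yl)-7-(2-methylbut-3-en-2-yl)benzofuran-5-carboxylate | C=CC(C)(C)c1c(O)c(C(=O)OC)c(O)c2cc(-c3cc(O)cc4c3CCC(C)(C)O4)oc12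
F4 | step 2 | 5-bromo-7-hydroxy-2,2-dimethylchroman-4-one | CC1(C)CC(=O)c2c(Br)cc(O)cc2O1
F5 | step 4 | methyl 5-bromo-2-(2-methoxy-2-oxoethyl)furan-3-carboxylate | COC(=O)Cc1oc(Br)cc1C(=O)OC
F6 | step 4 | 2-[7-(methoxymethoxy)-2,2-dimethylchroman-5-yl]-4,4,5,5-tetramethyl-1,3,2-dioxaborolane | COCOc1cc(B2OC(C)(C)C(C)(C)O2)c2CCC(C)(C)Oc2c1
F7 | step 8 | racemic S-ethyl 2-{3-(methoxycarbonyl)-5-[7-(methoxymethoxy)-2,2-dimethylchroman-5-yl]furan-2-yl}-3,3-dimethylpent-4-enethioate | C=CC(C)(C)C(C(=O)SCC)c1oc(-c2cc(OCOC)cc3c2CCC(C)(C)O3)cc1C(=O)OC
A1 | alternative 1 | 2-[3,5-bis(methoxymethoxy)-2-(3-methylbut-2-enyl)phenyl]-4,6-bis(methoxymethoxy)-7-(2-methylbut-3-en-2-yl)benzofuran | C=CC(C)(C)c1c(OCOC)cc(OCOC)c2cc(-c3cc(OCOC)cc(OCOC)c3CC=C(C)C)oc12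
A2 | alternative 1 | 4,6-bis(methoxymethoxy)-7-(2-methylbut-3-en-2-yl)benzofuran | C=CC(C)(C)c1c(OCOC)cc(OCOC)c2ccoc12
A3 | alternative 1 | 1-bromo-2-iodo-3,5-bis(methoxymethoxy)benzene | COCOc1cc(Br)c(I)c(OCOC)c1
A4 | alternative 2 | racemic methyl trans-4,6-bis(methoxymethoxy)-2-[7-(methoxymethoxy)-2,2-dimethylchroman-5-yl]-7-(2-methylbut-3-en-2-yl)-2,3-dihydrobenzofuran-3-carboxylate (one enantiomer drawn) | C=CC(C)(C)c1c(OCOC)cc(OCOC)c2c1O[C@H](c1cc(OCOC)cc3c1CCC(C)(C)O3)[C@H]2C(=O)OC
A5 | alternative 2 | racemic 5,7-bis(methoxymethoxy)-2-[7-(methoxymethoxy)-2,2-dimethylchroman-5-yl]-8-(2-methylbut-3-en-2-yl)chroman-4-one | C=CC(C)(C)c1c(OCOC)cc(OCOC)c2c1OC(c1cc(OCOC)cc3c1CCC(C)(C)O3)CC2=O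
A6 | alternative 3 | 4-(methoxymethoxy)-2-[7-(methoxymethoxy)-2,2-dimethylchroman-5-yl]-7-(2-methylbut-3-en-2-yl)benzofuran-6-ol | C=CC(C)(C)c1c(O)cc(OCOC)c2cc(-c3cc(OCOC)cc4c3CCC(C)(C)O4)oc12
A7 | alternative 3 | tert-butyl {7-acetyl-4-(methoxymethoxy)-2-[7-(methoxymethoxy)-2,2-dimethylchroman-5-yl]benzofuran-6-yl} carbonate | CC(=O)c1c(OC(=O)OC(C)(C)C)cc(OCOC)c2cc(-c3cc(OCOC)cc4c3CCC(C)(C)O4)oc12
A8 | alternative 3 | 4-(methoxymethoxy)-2-[7-(methoxymethoxy)-2,2-dimethylchroman-5-yl]-7-(propan-2-ylidene)benzofuran-6(7H)-one | CC(C)=C1C(=O)C=C(OCOC)c2cc(-c3cc(OCOC)cc4c3CCC(C)(C)O4)oc21
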